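**Plan**

1. Numbering is that of the hexahydroindene: C1–C3 are the cyclopentanone carbons (C2 is C=O), C3a/C7a the ring fusion, C4 the acid-bearing carbon, C5 the styryl-bearing carbon, C6=C7 the ring alkene. The retrosynthesis first lowers CO2H to CHO and the C2 ketone to a C2 silyl ether (activating group and oxidation level that keep the two α-ethyl centres from enolising).
2. The cyclohexene, with C6=C7 flanked by C5 and C7a and with C4/C3a as former dienophile carbons, is a Diels–Alder retron, and C1–C2–C3 is a three-atom tether. Cutting the ring-fusion bond C3a–C7a together with C4–C5 therefore opens both rings to an all-(E) open-chain tetraenal.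
3. The chain is cut at four C=C bonds (three Wittig reactions with one formyl ylide, one Horner–Wadsworth–Emmons reaction for the styryl end) and at the C1–C2 bond (auxiliary aldol with 2-ethylacrolein).
4. Forward: aldol → triene arm grown from the aldol carbonyl → hydroboration of the 2-ethylallyl end → last Wittig reaction, after which cyclohexene and cyclopentane close together in the same flask → desilylation, ketone oxidation, acid oxidation.
5. Stereochemistry: the auxiliary sets C1 and the temporary carbinol C2; C2 relays to C3 (anti hydroboration); C1, C3 and the alkene geometries relay to C3a, C4, C5 and C7a in the cycloaddition; C2 is then erased by oxidation.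

Key step: step 10

Assumption: the stabilised ylide 2-(triphenylphosphoranylidene)butanal (9) and (4R)-4-benzyl-1,3-thiazolidine-2-thione (1) are taken as purchasable reagents.

**Step 1**
Reactants: 1 (4R)-4-benzyl-1,3-thiazolidine-2-thione; 2 butanoyl chloride
Product: 3 (4R)-4-benzyl-3-butanoyl-1,3-thiazolidine-2-thione
Conditions: Et3N, DMAP (cat.), CH2Cl2, 0 °C → rt
Reagents that add atoms: none
Why: N-acylation of the thiazolidinethione nitrogen by the acid chloride (amide-type acylation) should be clean and creates no stereocenter.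

**Step 2**
Reactants: 3 (4R)-4-benzyl-3-butanoyl-1,3-thiazolidine-2-thione; 4 2-ethylacrolein (2-methylidenebutanal)
Product: 6 (4R)-4-benzyl-3-[(2R,3R)-2-ethyl-3-hydroxy-4-methylidenehexanoyl]-1,3-thiazolidine-2-thione, via chlorotitanium Z-enolate 5 (not isolated)
Conditions: TiCl4 (1.05 equiv), i-Pr2NEt (1.1 equiv), N-methyl-2-pyrrolidinone (1.0 equiv), CH2Cl2, 0 °C; then 4, 0 °C
Reagents that add atoms: none
Why: Titanium-mediated thiazolidinethione syn-aldol (Crimmins-type, Evans-syn sense): the (Z)-enolate 5 should add to the aldehyde carbonyl through a closed Zimmerman–Traxler transition state on the enolate face remote from the benzyl group, which sets C2 (R) and C3 (R) of the acyl chain in one event.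

**Step 3**
Reactants: 6 (4R)-4-benzyl-3-[(2R,3R)-2-ethyl-3-hydroxy-4-methylidenehexanoyl]-1,3-thiazolidine-2-thione
Product: 7 (4R)-4-benzyl-3-[(2R,3R)-3-(tert-butyldimethylsilyloxy)-2-ethyl-4-methylidenehexanoyl]-1,3-thiazolidine-2-thione
Conditions: TBSOTf, 2,6-lutidine, CH2Cl2, −78 → 0 °C
Reagents that add atoms: tert-butyldimethylsilyl trifluoromethanesulfonate, CC(C)(C)[Si](C)(C)OS(=O)(=O)C(F)(F)F
Why: Silyl triflate silylation of the hindered secondary alcohol under 2,6-lutidine buffering should leave the thioimide and both stereocenters untouched.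

**Step 4**
Reactants: 7 (4R)-4-benzyl-3-[(2R,3R)-3-(tert-butyldimethylsilyloxy)-2-ethyl-4-methylidenehexanoyl]-1,3-thiazolidine-2-thione
Product: 8 (2R,3R)-3-(tert-butyldimethylsilyloxy)-2-ethyl-4-methylidenehexanal
Conditions: i-Bu2AlH (1.5 equiv), CH2Cl2, −78 °C
Reagents that add atoms: none
Why: Direct hydride reduction of an N-acyl thiazolidinethione stops at the aldehyde because the aluminium-bound tetrahedral adduct collapses only on work-up, and at −78 °C the α-stereocenter should be preserved.

**Step 5**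
Reactants: 8 (2R,3R)-3-(tert-butyldimethylsilyloxy)-2-ethyl-4-methylidenehexanal; 9 2-(triphenylphosphoranylidene)butanal
Product: 10 (2E,4S,5R)-5-(tert-butyldimethylsilyloxy)-2,4-diethyl-6-methylideneoct-2-enal
Conditions: PhMe, 90 °C
Reagents that add atoms: none
Why: Wittig olefination with a stabilised α-branched formyl ylide should give the (E)-trisubstituted enal; no stereocenter is formed and the neutral conditions should spare the α-center.

**Step 6**
Reactants: 10 (2E,4S,5R)-5-(tert-butyldimethylsilyloxy)-2,4-diethyl-6-methylideneoct-2-enal; 9 2-(triphenylphosphoranylidene)butanal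
Product: 11 (2E,4E,6S,7R)-7-(tert-butyldimethylsilyloxy)-2,4,6-triethyl-8-methylidenedeca-2,4-dienal
Conditions: PhMe, 110 °C
Reagents that add atoms: none
Why: A second Wittig olefination with the same stabilised ylide should extend the enal to the (2E,4E)-dienal, the less electrophilic product being slower to react again.

**Step 7**
Reactants: 11 (2E,4E,6S,7R)-7-(tert-butyldimethylsilyloxy)-2,4,6-triethyl-8-methylidenedeca-2,4-dienal; 12 diethyl benzylphosphonate
Product: 13 [(1E,3E,5E,7S,8R)-8-(tert-butyldimethylsilyloxy)-3,5,7-triethyl-9-methylideneundeca-1,3,5-trien-1-yl]benzene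
Conditions: NaN(SiMe3)2, THF, −78 °C → rt
Reagents that add atoms: none
Why: Horner–Wadsworth–Emmons olefination with the benzylphosphonate anion should give the (E)-styryl alkene, and the C7–H bond, held in the diene plane by allylic strain, should resist vinylogous deprotonation.

**Step 8**
Reactants: 13 [(1E,3E,5E,7S,8R)-8-(tert-butyldimethylsilyloxy)-3,5,7-triethyl-9-methylideneundeca-1,3,5-trien-1-yl]benzene
Product: 15 (2S,3R,4S,5E,7E,9E)-3-(tert-butyldimethylsilyloxy)-2,4,6,8-tetraethyl-10-phenyldeca-5,7,9-trien-1-ol, via B-alkyl-9-BBN borane 14 (not isolated)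
Conditions: 9-BBN, THF, 0 °C → rt; then NaOH, H2O2, H2O, 0 °C
Reagents that add atoms: hydrogen peroxide, OO
Why: Hydroboration–oxidation: 9-BBN should add only to the 1,1-disubstituted alkene (boron at CH2) and, in the allylic-strain-minimised conformer of the silyloxy-bearing center, from the face opposite the branched carbon chain, giving the 2,3-anti alcohol (new center 2S) after oxidation with retention.

**Step 9**
Reactants: 15 (2S,3R,4S,5E,7E,9E)-3-(tert-butyldimethylsilyloxy)-2,4,6,8-tetraethyl-10-phenyldeca-5,7,9-trien-1-ol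
Product: 16 (2R,3R,4S,5E,7E,9E)-3-(tert-butyldimethylsilyloxy)-2,4,6,8-tetraethyl-10-phenyldeca-5,7,9-trienal
Conditions: Dess–Martin periodinane, CH2Cl2, 0 °C → rt
Reagents that add atoms: none
Why: Dess–Martin oxidation of the primary alcohol should give the aldehyde under near-neutral conditions without epimerising the new α-center.

**Step 10**
Reactants: 16 (2R,3R,4S,5E,7E,9E)-3-(tert-butyldimethylsilyloxy)-2,4,6,8-tetraethyl-10-phenyldeca-5,7,9-trienal; 9 2-(triphenylphosphoranylidene)butanal
Product: 18 (1S,2R,3S,3aR,4R,5S,7aR)-2-(tert-butyldimethylsilyloxy)-1,3,4,5,7-pentaethyl-5-[(E)-2-phenylethenyl]-2,3,3a,4,5,7a-hexahydro-1H-indene-4-carbaldehyde, via open-chain tetraenal 17 (not isolated)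
Conditions: PhMe (0.02 M), BHT (cat.), 90 °C; then 110 °C, sealed tube
Reagents that add atoms: none
Why: A Wittig olefination with the stabilised ylide 9 should first give the (E)-2-ethyl enal 17, in which the C7–C10 diene and the C2=C3 enal are joined by a three-atom tether, and continued heating should trigger a concerted, asynchronous, normal-electron-demand intramolecular [4+2] cycloaddition that forms C3–C7 (the ring-fusion bond) and C2–C10 of 17. The closest known reaction type is the thermal type 1 intramolecular Diels–Alder reaction of 1,3,8-nonatrienes carrying a terminal carbonyl group, which gives trans-fused hydrindenes, run here in tandem with the olefination. The cyclohexene ring closes by the cycloaddition itself (both new σ bonds), and the cyclopentane ring closes as the fused (not bridged) tether ring when the ring-fusion bond forms. C5 and C4 of 18 follow from suprafacial addition to the (E,E)-diene and the (E)-enal (styryl outside, formyl endo, hence cis to each other), the trans fusion at C3a/C7a follows from the formyl-endo, tether-exo transition state, and the absolute sense follows from the two ethyl-bearing centers C4 and C6 of 17, each of which keeps its C–H bond eclipsed with the adjacent alkene to avoid allylic 1,3-strain with the ethyl group on C2 or C8. The step needs the trans-fused endo adduct on one diene face and reaction of the inner diene, not the styryl-terminated one; the first is secured because only this transition state satisfies the allylic-strain preference of both centers at once (each cis-fused alternative violates one, the other trans-fused one violates both), the second because the tether allows only a five-membered ring.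

**Step 11**
Reactants: 18 (1S,2R,3S,3aR,4R,5S,7aR)-2-(tert-butyldimethylsilyloxy)-1,3,4,5,7-pentaethyl-5-[(E)-2-phenylethenyl]-2,3,3a,4,5,7a-hexahydro-1H-indene-4-carbaldehyde
Product: 19 (1S,2R,3S,3aR,4R,5S,7aR)-1,3,4,5,7-pentaethyl-2-hydroxy-5-[(E)-2-phenylethenyl]-2,3,3a,4,5,7a-hexahydro-1H-indene-4-carbaldehyde
Conditions: Bu4NF, THF, rt → 45 °C
Reagents that add atoms: none
Why: Fluoride-induced desilylation (strong Si–F bond) should free the hindered secondary alcohol; the aldehyde has no α-hydrogen and no epimerisable center is present at this stage.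

**Step 12**
Reactants: 19 (1S,2R,3S,3aR,4R,5S,7aR)-1,3,4,5,7-pentaethyl-2-hydroxy-5-[(E)-2-phenylethenyl]-2,3,3a,4,5,7a-hexahydro-1H-indene-4-carbaldehyde
Product: 20 (1S,3S,3aR,4R,5S,7aR)-1,3,4,5,7-pentaethyl-2-oxo-5-[(E)-2-phenylethenyl]-2,3,3a,4,5,7a-hexahydro-1H-indene-4-carbaldehyde
Conditions: Dess–Martin periodinane, CH2Cl2, rt
Reagents that add atoms: none
Why: Dess–Martin oxidation of the secondary alcohol should give the cyclopentanone and erase the temporary carbinol stereocenter, while the neutral conditions should leave the two α-ethyl centers, already in the all-trans arrangement, untouched.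

**Step 13**
Reactants: 20 (1S,3S,3aR,4R,5S,7aR)-1,3,4,5,7-pentaethyl-2-oxo-5-[(E)-2-phenylethenyl]-2,3,3a,4,5,7a-hexahydro-1H-indene-4-carbaldehyde
Product: 21 (1S,3S,3aR,4R,5S,7aR)-1,3,4,5,7-pentaethyl-2-oxo-5-[(E)-2-phenylethenyl]-2,3,3a,4,5,7a-hexahydro-1H-indene-4-carboxylic acid (CNP0132298.1)
Conditions: NaClO2, NaH2PO4, 2-methyl-2-butene, t-BuOH/H2O, rt
Reagents that add atoms: sodium chlorite, [Na+].[O-]Cl=O
Why: Pinnick oxidation should convert the hindered, non-enolisable aldehyde into the carboxylic acid, with 2-methyl-2-butene trapping HOCl so that the ring alkene, the styrene and the ketone α-centers are not affected.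

**Compound list**

1 | (4R)-4-benzyl-1,3-thiazolidine-2-thione | S=C1SC[C@@H](Cc2ccccc2)N1 | starting material
2 | butanoyl chloride | CCCC(=O)Cl | starting material
3 | (4R)-4-benzyl-3-butanoyl-1,3-thiazolidine-2-thione | S=C1SC[C@@H](Cc2ccccc2)N1C(=O)CCC | intermediate
4 | 2-ethylacrolein (2-methylidenebutanal) | CCC(=C)C=O | starting material
5 | trichlorotitanium (Z)-enolate of 3 (O–Ti cis to the ethyl group) | S=C1SC[C@@H](Cc2ccccc2)N1/C(O[Ti](Cl)(Cl)Cl)=C/CC | intermediate (not isolated)
6 | (4R)-4-benzyl-3-[(2R,3R)-2-ethyl-3-hydroxy-4-methylidenehexanoyl]-1,3-thiazolidine-2-thione | S=C1SC[C@@H](Cc2ccccc2)N1C(=O)[C@H](CC)[C@@H](O)C(=C)CC | intermediate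
7 | (4R)-4-benzyl-3-[(2R,3R)-3-(tert-butyldimethylsilyloxy)-2-ethyl-4-methylidenehexanoyl]-1,3-thiazolidine-2-thione | S=C1SC[C@@H](Cc2ccccc2)N1C(=O)[C@H](CC)[C@@H](O[Si](C)(C)C(C)(C)C)C(=C)CC | intermediate
8 | (2R,3R)-3-(tert-butyldimethylsilyloxy)-2-ethyl-4-methylidenehexanal | O=C[C@H](CC)[C@@H](O[Si](C)(C)C(C)(C)C)C(=C)CC | intermediate
9 | 2-(triphenylphosphoranylidene)butanal | CCC(C=O)=P(c1ccccc1)(c1ccccc1)c1ccccc1 | starting material
10 | (2E,4S,5R)-5-(tert-butyldimethylsilyloxy)-2,4-diethyl-6-methylideneoct-2-enal | O=C/C(CC)=C/[C@H](CC)[C@@H](O[Si](C)(C)C(C)(C)C)C(=C)CC | intermediate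
11 | (2E,4E,6S,7R)-7-(tert-butyldimethylsilyloxy)-2,4,6-triethyl-8-methylidenedeca-2,4-dienal | O=C/C(CC)=C/C(CC)=C/[C@H](CC)[C@@H](O[Si](C)(C)C(C)(C)C)C(=C)CC | intermediate
12 | diethyl benzylphosphonate | CCOP(=O)(Cc1ccccc1)OCC | starting material
13 | [(1E,3E,5E,7S,8R)-8-(tert-butyldimethylsilyloxy)-3,5,7-triethyl-9-methylideneundeca-1,3,5-trien-1-yl]benzene | c1ccccc1/C=C/C(CC)=C/C(CC)=C/[C@H](CC)[C@@H](O[Si](C)(C)C(C)(C)C)C(=C)CC | intermediate
14 | B-alkyl-9-borabicyclo[3.3.1]nonane from addition of B–H across the 1,1-disubstituted alkene of 13 (boron on the terminal CH2; the three sp3 centers as in 15) | c1ccccc1/C=C/C(CC)=C/C(CC)=C/[C@H](CC)[C@@H](O[Si](C)(C)C(C)(C)C)[C@@H](CC)CB1C2CCCC1CCC2 | intermediate (not isolated)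
15 | (2S,3R,4S,5E,7E,9E)-3-(tert-butyldimethylsilyloxy)-2,4,6,8-tetraethyl-10-phenyldeca-5,7,9-trien-1-ol | c1ccccc1/C=C/C(CC)=C/C(CC)=C/[C@H](CC)[C@@H](O[Si](C)(C)C(C)(C)C)[C@@H](CC)CO | intermediate
16 | (2R,3R,4S,5E,7E,9E)-3-(tert-butyldimethylsilyloxy)-2,4,6,8-tetraethyl-10-phenyldeca-5,7,9-trienal | c1ccccc1/C=C/C(CC)=C/C(CC)=C/[C@H](CC)[C@@H](O[Si](C)(C)C(C)(C)C)[C@@H](CC)C=O | intermediate
17 | (2E,4S,5R,6S,7E,9E,11E)-5-(tert-butyldimethylsilyloxy)-2,4,6,8,10-pentaethyl-12-phenyldodeca-2,7,9,11-tetraenal | c1ccccc1/C=C/C(CC)=C/C(CC)=C/[C@H](CC)[C@@H](O[Si](C)(C)C(C)(C)C)[C@@H](CC)/C=C(CC)/C=O | intermediate (not isolated)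
18 | (1S,2R,3S,3aR,4R,5S,7aR)-2-(tert-butyldimethylsilyloxy)-1,3,4,5,7-pentaethyl-5-[(E)-2-phenylethenyl]-2,3,3a,4,5,7a-hexahydro-1H-indene-4-carbaldehyde | CCC1=C[C@@](/C=C/c2ccccc2)(CC)[C@](CC)(C=O)[C@@H]2[C@@H]1[C@H](CC)[C@@H](O[Si](C)(C)C(C)(C)C)[C@H]2CC | intermediate
19 | (1S,2R,3S,3aR,4R,5S,7aR)-1,3,4,5,7-pentaethyl-2-hydroxy-5-[(E)-2-phenylethenyl]-2,3,3a,4,5,7a-hexahydro-1H-indene-4-carbaldehyde | CCC1=C[C@@](/C=C/c2ccccc2)(CC)[C@](CC)(C=O)[C@@H]2[C@@H]1[C@H](CC)[C@@H](O)[C@H]2CC | intermediate
20 | (1S,3S,3aR,4R,5S,7aR)-1,3,4,5,7-pentaethyl-2-oxo-5-[(E)-2-phenylethenyl]-2,3,3a,4,5,7a-hexahydro-1H-indene-4-carbaldehyde | CCC1=C[C@@](/C=C/c2ccccc2)(CC)[C@](CC)(C=O)[C@@H]2[C@@H]1[C@H](CC)C(=O)[C@H]2CC | intermediate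
21 | (1S,3S,3aR,4R,5S,7aR)-1,3,4,5,7-pentaethyl-2-oxo-5-[(E)-2-phenylethenyl]-2,3,3a,4,5,7a-hexahydro-1H-indene-4-carboxylic acid | CCC1=C[C@@](/C=C/c2ccccc2)(CC)[C@](CC)(C(=O)O)[C@@H]2[C@@H]1[C@H](CC)C(=O)[C@H]2CC | target

**Step count**

Total step count: 13. Longest linear sequence: 13 steps (1 → 21).

**Steps most likely to fail**

1. Step 10 (tandem olefination/cycloaddition). Ring closure may lag behind the olefination. Prolonged heating could then allow a 1,5-hydrogen shift from the inside ethyl group of the diene, or erode the endo preference because the α-ethyl group of the enal competes with the formyl group for the endo position. Fallback, setting out from 16: the dienophile is installed as an isolable ester and the ring closure is run as a separate, Lewis-acid-promoted step. Horner–Wadsworth–Emmons reaction of 16 with triethyl 2-phosphonobutyrate (LiCl, DBU, MeCN, rt) should give the open-chain ethyl tetraenoate F1. Me2AlCl (CH2Cl2, −40 → 0 °C) should then promote the same cycloaddition through the ester-endo transition state to the ester cycloadduct F2. i-Bu2AlH (CH2Cl2, −78 → 0 °C) should reduce the hindered ester to the neopentyl alcohol F3, and Dess–Martin oxidation of F3 returns to the route at 18.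

2. Step 8 (hydroboration in the presence of the triene). The hindered 1,1-disubstituted alkene may react so slowly that 9-BBN begins to add to the styryl triene, which would mean loss of chemoselectivity. Fallback, setting out from 10: the hydroboration is moved ahead of triene construction. Luche reduction of 10 (NaBH4, CeCl3·7H2O, MeOH, 0 °C) should give the allylic alcohol F4. 9-BBN followed by NaOH/H2O2 should hydroborate only the 1,1-disubstituted alkene, anti as in step 8, to give the diol F5. MnO2 (CH2Cl2, rt) should oxidise only the allylic alcohol to the hydroxy enal F6. Wittig reaction with 9 (PhMe, 110 °C) should give the hydroxy dienal F7, and Horner–Wadsworth–Emmons reaction of F7 with 12 (excess NaN(SiMe3)2, THF) returns to the route at 15.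

3. Step 6 (second Wittig olefination). Addition of the stabilised ylide to the hindered α-ethyl enal may be so slow that over-homologation of the product or thermal degradation competes. Fallback, setting out from 10: the more nucleophilic anion of triethyl 2-phosphonobutyrate (NaH, THF, 0 °C → rt) should give the dienoate F8. i-Bu2AlH (CH2Cl2, −78 °C) should give the dienol F9, and MnO2 oxidation of F9 (CH2Cl2, rt) returns to the route at 11.

**Further compounds**

F1 | step 10 | ethyl (2E,4S,5R,6S,7E,9E,11E)-5-(tert-butyldimethylsilyloxy)-2,4,6,8,10-pentaethyl-12-phenyldodeca-2,7,9,11-tetraenoate | c1ccccc1/C=C/C(CC)=C/C(CC)=C/[C@H](CC)[C@@H](O[Si](C)(C)C(C)(C)C)[C@@H](CC)/C=C(CC)/C(=O)OCC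
F2 | step 10 | ethyl (1S,2R,3S,3aR,4R,5S,7aR)-2-(tert-butyldimethylsilyloxy)-1,3,4,5,7-pentaethyl-5-[(E)-2-phenylethenyl]-2,3,3a,4,5,7a-hexahydro-1H-indene-4-carboxylate | CCC1=C[C@@](/C=C/c2ccccc2)(CC)[C@](CC)(C(=O)OCC)[C@@H]2[C@@H]1[C@H](CC)[C@@H](O[Si](C)(C)C(C)(C)C)[C@H]2CC
F3 | step 10 | [(1S,2R,3S,3aR,4R,5S,7aR)-2-(tert-butyldimethylsilyloxy)-1,3,4,5,7-pentaethyl-5-[(E)-2-phenylethenyl]-2,3,3a,4,5,7a-hexahydro-1H-inden-4-yl]methanol | CCC1=C[C@@](/C=C/c2ccccc2)(CC)[C@](CC)(CO)[C@@H]2[C@@H]1[C@H](CC)[C@@H](O[Si](C)(C)C(C)(C)C)[C@H]2CC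
F4 | step 8 | (2E,4S,5R)-5-(tert-butyldimethylsilyloxy)-2,4-diethyl-6-methylideneoct-2-en-1-ol | OC/C(CC)=C/[C@H](CC)[C@@H](O[Si](C)(C)C(C)(C)C)C(=C)CC
F5 | step 8 | (2E,4S,5R,6S)-5-(tert-butyldimethylsilyloxy)-2,4,6-triethylhept-2-ene-1,7-diol | OC/C(CC)=C/[C@H](CC)[C@@H](O[Si](C)(C)C(C)(C)C)[C@@H](CC)CO
F6 | step 8 | (2E,4S,5R,6S)-5-(tert-butyldimethylsilyloxy)-2,4,6-triethyl-7-hydroxyhept-2-enal | O=C/C(CC)=C/[C@H](CC)[C@@H](O[Si](C)(C)C(C)(C)C)[C@@H](CC)CO
F7 | step 8 | (2E,4E,6S,7R,8S)-7-(tert-butyldimethylsilyloxy)-2,4,6,8-tetraethyl-9-hydroxynona-2,4-dienal | O=C/C(CC)=C/C(CC)=C/[C@H](CC)[C@@H](O[Si](C)(C)C(C)(C)C)[C@@H](CC)CO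
F8 | step 6 | ethyl (2E,4E,6S,7R)-7-(tert-butyldimethylsilyloxy)-2,4,6-triethyl-8-methylidenedeca-2,4-dienoate | CCOC(=O)/C(CC)=C/C(CC)=C/[C@H](CC)[C@@H](O[Si](C)(C)C(C)(C)C)C(=C)CC
F9 | step 6 | (2E,4E,6S,7R)-7-(tert-butyldimethylsilyloxy)-2,4,6-triethyl-8-methylidenedeca-2,4-dien-1-ol | OC/C(CC)=C/C(CC)=C/[C@H](CC)[C@@H](O[Si](C)(C)C(C)(C)C)C(=C)CC
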